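Numbering: decahydroquinoline N1, C2–C8a; side chain C1′–C8′. Retrosynthesis cuts the C3 ester, turns N1–H/C2–CH3 back into an oxazolidinone ring N1–CO–O–CH2–C2, then cuts C4a–C8a and C5–C6 together, then C4a=C5 (Wittig) and C3–C4 (allylation).
Enabling feature: the carbocycle C4a–C5–C6–C7–C8–C8a carries N1 on C8a, C4 on C4a and C1′ on C5, all cis, and N1 is joined to C4a by the chain C2–C3–C4. This is the retron of an intramolecular [4+2] of an (E)-1-amidodiene (C8a=C8–C7=C6) with a (Z)-alkene (C4a=C5).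
Forward: side-chain phosphonium salt (steps 1–3); D-serine-derived aldehyde, allylation, benzylation, ozonolysis, (Z)-Wittig (steps 4–7); oxazolidinone and N-dienyl group (steps 8–10); one cycloaddition closes the carbocycle and the piperidine (step 11).
Thiolate opening and Raney Ni then turn the oxazolidinone CH2–O into the C2 methyl, free N1–H and saturate C7=C8; Boc protection, debenzylation, esterification and deprotection finish (steps 12–16).
Stereochemistry: C2 from the D-serine-derived aldehyde (its CH2O carbon becomes the C2 methyl), C3 from reagent-controlled allylboration, C5′ from (R)-1,2-epoxypentane, C4a/C5/C8a from the cycloaddition (alkene geometry, endo tether, oxazolidinone-locked chair).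

Key step: step 11

Step 1
Reactants: 1 (R)-2-propyloxirane; 2 1-bromo-4-chlorobutane
Product: 4 (4R)-9-chlorononan-4-ol, via (4-chlorobutyl)magnesium bromide 3 (not isolated)
Conditions: 2, Mg, THF, 0–20 °C; then 1, CuI (cat.), −30 → 0 °C; H2O
Reagents that add atoms: none
Why: Copper-catalysed Grignard opening of a terminal epoxide (SN2 at the CH2 terminus) after selective Mg insertion into the C–Br bond, so the C5′ carbinol centre of 1 is carried over untouched.

Step 2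
Reactants: 4 (4R)-9-chlorononan-4-ol
Product: 5 tert-butyl{[(4R)-9-chlorononan-4-yl]oxy}diphenylsilane
Conditions: TBDPSCl, imidazole, DMF, rt
Reagents that add atoms: tert-butyl(chloro)diphenylsilane, CC(C)(C)[Si](Cl)(c1ccccc1)c1ccccc1
Why: Silylation of the secondary alcohol (silyl ether formation) gives an acid-, base- and heat-stable mask for C5′–OH.

Step 3
Reactants: 5 tert-butyl{[(4R)-9-chlorononan-4-yl]oxy}diphenylsilane
Product: 7 {(6R)-6-[(tert-butyldiphenylsilyl)oxy]nonyl}triphenylphosphonium iodide, via iodide 6 (not isolated)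
Conditions: NaI, PPh3, MeCN, reflux
Reagents that add atoms: triphenylphosphine, c1ccccc1P(c1ccccc1)c1ccccc1; sodium iodide, [Na+].[I-]
Why: Finkelstein halide exchange followed by SN2 quaternisation of PPh3 at the primary carbon (phosphonium salt formation).

Step 4
Reactants: 8 tert-butyl (4R)-4-formyl-2,2-dimethyl-1,3-oxazolidine-3-carboxylate; 9 (+)-B-allyldiisopinocampheylborane, (+)-Ipc2B(allyl), the (−)-α-pinene-derived reagent
Product: 11 tert-butyl (4R)-4-[(1R)-1-hydroxybut-3-en-1-yl]-2,2-dimethyl-1,3-oxazolidine-3-carboxylate, via borinate ester 10 (not isolated)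
Conditions: Et2O, −78 °C; then NaOH, H2O2, 0 °C → rt
Reagents that add atoms: none
Why: Asymmetric allylboration (Brown allylation) through a chair Zimmerman–Traxler transition state, in which this reagent enantiomer should deliver allyl to the re face and set C3 as (R), syn to nitrogen, under reagent control over the modest Felkin–Anh bias.

Step 5
Reactants: 11 tert-butyl (4R)-4-[(1R)-1-hydroxybut-3-en-1-yl]-2,2-dimethyl-1,3-oxazolidine-3-carboxylate
Product: 12 tert-butyl (4R)-4-[(1R)-1-(benzyloxy)but-3-en-1-yl]-2,2-dimethyl-1,3-oxazolidine-3-carboxylate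
Conditions: 2-benzyloxy-1-methylpyridinium triflate, MgO, PhCF3, 83 °C
Reagents that add atoms: 2-(benzyloxy)-1-methylpyridinium trifluoromethanesulfonate, C[n+]1ccccc1OCc1ccccc1.[O-]S(=O)(=O)C(F)(F)F
Why: O-Benzylation by thermal benzyl transfer under neutral conditions, which avoids the alkoxide that would attack the neighbouring Boc group.

Step 6
Reactants: 12 tert-butyl (4R)-4-[(1R)-1-(benzyloxy)but-3-en-1-yl]-2,2-dimethyl-1,3-oxazolidine-3-carboxylate
Product: 14 tert-butyl (4R)-4-[(1R)-1-(benzyloxy)-3-oxopropyl]-2,2-dimethyl-1,3-oxazolidine-3-carboxylate, via ozonide 13 (not isolated)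
Conditions: O3, CH2Cl2, −78 °C; then PPh3, −78 °C → rt
Reagents that add atoms: ozone, [O-][O+]=O
Why: Ozonolysis with reductive work-up cleaves the terminal alkene to the aldehyde that becomes C4a, without touching the stereocentres.

Step 7
Reactants: 14 tert-butyl (4R)-4-[(1R)-1-(benzyloxy)-3-oxopropyl]-2,2-dimethyl-1,3-oxazolidine-3-carboxylate; 7 {(6R)-6-[(tert-butyldiphenylsilyl)oxy]nonyl}triphenylphosphonium iodide
Product: 16 tert-butyl (4R)-4-[(1R,3Z,9R)-1-(benzyloxy)-9-[(tert-butyldiphenylsilyl)oxy]dodec-3-en-1-yl]-2,2-dimethyl-1,3-oxazolidine-3-carboxylate, via phosphonium ylide 15 (not isolated)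
Conditions: 7, NaN(SiMe3)2, THF, −78 → 0 °C; then 14, −78 °C → rt
Reagents that add atoms: none
Why: Salt-free Wittig olefination with a non-stabilised ylide should give the (Z)-alkene C4a=C5 under kinetic control (cis-oxaphosphetane), the geometry that later fixes C5 relative to C4a.

Step 8
Reactants: 16 tert-butyl (4R)-4-[(1R,3Z,9R)-1-(benzyloxy)-9-[(tert-butyldiphenylsilyl)oxy]dodec-3-en-1-yl]-2,2-dimethyl-1,3-oxazolidine-3-carboxylate
Product: 17 tert-butyl N-[(2R,3R,5Z,11R)-3-(benzyloxy)-11-[(tert-butyldiphenylsilyl)oxy]-1-hydroxytetradec-5-en-2-yl]carbamate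
Conditions: p-TsOH·H2O (cat.), MeOH, rt
Reagents that add atoms: none
Why: Acid-catalysed methanolysis of the N,O-acetonide (transketalisation) frees the primary alcohol while the Boc group, the benzyl ether and the TBDPS ether should be stable.

Step 9
Reactants: 17 tert-butyl N-[(2R,3R,5Z,11R)-3-(benzyloxy)-11-[(tert-butyldiphenylsilyl)oxy]-1-hydroxytetradec-5-en-2-yl]carbamate
Product: 18 (4R)-4-[(1R,3Z,9R)-1-(benzyloxy)-9-[(tert-butyldiphenylsilyl)oxy]dodec-3-en-1-yl]-1,3-oxazolidin-2-one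
Conditions: NaH, THF, 0 °C → rt; H2O
Reagents that add atoms: none
Why: Intramolecular acyl substitution, in which the primary alkoxide attacks the Boc carbonyl (5-exo-trig) and expels tert-butoxide, gives the oxazolidinone that both activates nitrogen and ties C2 to it.

Step 10
Reactants: 18 (4R)-4-[(1R,3Z,9R)-1-(benzyloxy)-9-[(tert-butyldiphenylsilyl)oxy]dodec-3-en-1-yl]-1,3-oxazolidin-2-one; 19 (E)-but-2-enal
Product: 20 (4R)-4-[(1R,3Z,9R)-1-(benzyloxy)-9-[(tert-butyldiphenylsilyl)oxy]dodec-3-en-1-yl]-3-[(1E)-buta-1,3-dien-1-yl]-1,3-oxazolidin-2-one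
Conditions: 19 (excess), PPTS (cat.), BHT, toluene, reflux, 4 Å molecular sieves
Reagents that add atoms: none
Why: Acid-catalysed condensation of the carbamate N–H with the enal (N-acyl hemiaminal, N-acyliminium ion, loss of the γ-proton), a known route to N-dienyl lactams, should give the conjugated (E)-dienamide as the thermodynamic isomer.

Step 11
Reactants: 20 (4R)-4-[(1R,3Z,9R)-1-(benzyloxy)-9-[(tert-butyldiphenylsilyl)oxy]dodec-3-en-1-yl]-3-[(1E)-buta-1,3-dien-1-yl]-1,3-oxazolidin-2-one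
Product: 21 (3aR,4R,5aS,6S,9aR)-4-(benzyloxy)-6-{(5R)-5-[(tert-butyldiphenylsilyl)oxy]octyl}-3,3a,4,5,5a,6,7,9a-octahydro-1H-[1,3]oxazolo[3,4-a]quinolin-1-one
Conditions: toluene (0.01 M), BHT, sealed tube, 190 °C
Reagents that add atoms: none
Why: Thermal, concerted but asynchronous [4+2] cycloaddition (type 1 intramolecular Diels–Alder) of the (E)-1-amidodiene C8a=C8–C7=C6 with the unactivated (Z)-alkene C4a=C5, the closest known reaction type being the thermal cyclisation of N-acyl-N-(1,3-dienyl)amines to cis-fused octahydroquinolines. The cyclohexene closes through both new bonds and the piperidine through the C4a–C8a bond alone, with C2–C3–C4 as the three-atom tether between N1 and C4a. Suprafacial addition to the (Z)-alkene puts C4 and C1′ cis at C4a/C5, and the tether-under-diene (endo) mode puts N1 and C4 cis at C8a/C4a, which is the cis ring fusion. The π-face follows from a chair-like tether in which the fused oxazolidinone holds the C2–CH2O bond in the carbamate plane (equatorial), so that the cis-related C3–OBn is axial, C5 equatorial and the diene carbon C8 axial and trans to the C2 substituent, the 2,8a-trans array of the target. The step needs endo over exo and one π-face: the exo (trans-fusing) mode would push C8 into the carbamate plane against the carbonyl oxygen (allylic 1,3-strain), and the other face would need a boat-like tether. High dilution and BHT should suppress polymerisation of the dienamide.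

Step 12
Reactants: 21 (3aR,4R,5aS,6S,9aR)-4-(benzyloxy)-6-{(5R)-5-[(tert-butyldiphenylsilyl)oxy]octyl}-3,3a,4,5,5a,6,7,9a-octahydro-1H-[1,3]oxazolo[3,4-a]quinolin-1-one
Product: 23 (2S,3R,4aS,5S,8aR)-3-(benzyloxy)-5-{(5R)-5-[(tert-butyldiphenylsilyl)oxy]octyl}-2-[(phenylsulfanyl)methyl]-1,2,3,4,4a,5,6,8a-octahydroquinoline, via sodium carbamate 22 (not isolated)
Conditions: PhSNa, DMF, 120 °C; then H2O
Reagents that add atoms: sodium benzenethiolate, [Na+].[S-]c1ccccc1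
Why: SN2 opening of the cyclic carbamate at its O–CH2 carbon by thiolate (alkyl–oxygen cleavage, oxazolidinone as latent aziridine equivalent) and decarboxylation on work-up should unmask N1–H and leave a C–S bond on the future methyl carbon, with no stereocentre touched.

Step 13
Reactants: 23 (2S,3R,4aS,5S,8aR)-3-(benzyloxy)-5-{(5R)-5-[(tert-butyldiphenylsilyl)oxy]octyl}-2-[(phenylsulfanyl)methyl]-1,2,3,4,4a,5,6,8a-octahydroquinoline
Product: 24 (2R,3R,4aS,5S,8aR)-3-(benzyloxy)-5-{(5R)-5-[(tert-butyldiphenylsilyl)oxy]octyl}-2-methyldecahydroquinoline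
Conditions: Raney Ni, H2 (1 atm), EtOH, rt
Reagents that add atoms: none
Why: Raney Ni hydrogenolysis of the C–S bonds (desulfurisation) turns CH2SPh into the C2 methyl group, and the same catalyst hydrogenates C7=C8, which creates no stereocentre; the benzyl and silyl ethers should survive at room temperature.

Step 14
Reactants: 24 (2R,3R,4aS,5S,8aR)-3-(benzyloxy)-5-{(5R)-5-[(tert-butyldiphenylsilyl)oxy]octyl}-2-methyldecahydroquinoline
Product: 26 tert-butyl (2R,3R,4aS,5S,8aR)-5-{(5R)-5-[(tert-butyldiphenylsilyl)oxy]octyl}-3-hydroxy-2-methyloctahydroquinoline-1(2H)-carboxylate, via N-Boc benzyl ether 25 (not isolated)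
Conditions: Boc2O, MeOH, 45 °C; then H2 (1 atm), Pd(OH)2/C, rt
Reagents that add atoms: di-tert-butyl dicarbonate, CC(C)(C)OC(=O)OC(=O)OC(C)(C)C
Why: Carbamate formation on the secondary amine followed by catalytic hydrogenolysis of the benzyl ether frees C3–OH alone; no amine base is added because amines retard O-debenzylation.

Step 15
Reactants: 26 tert-butyl (2R,3R,4aS,5S,8aR)-5-{(5R)-5-[(tert-butyldiphenylsilyl)oxy]octyl}-3-hydroxy-2-methyloctahydroquinoline-1(2H)-carboxylate; 27 (2E)-oct-2-enoic acid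
Product: 28 tert-butyl (2R,3R,4aS,5S,8aR)-5-{(5R)-5-[(tert-butyldiphenylsilyl)oxy]octyl}-2-methyl-3-{[(2E)-oct-2-enoyl]oxy}octahydroquinoline-1(2H)-carboxylate
Conditions: 27, DCC, DMAP (cat.), CH2Cl2, 0 °C → rt
Reagents that add atoms: none
Why: Steglich esterification (carbodiimide activation, acyl transfer through DMAP) acylates C3–OH with retention while nitrogen is blocked.

Step 16
Reactants: 28 tert-butyl (2R,3R,4aS,5S,8aR)-5-{(5R)-5-[(tert-butyldiphenylsilyl)oxy]octyl}-2-methyl-3-{[(2E)-oct-2-enoyl]oxy}octahydroquinoline-1(2H)-carboxylate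
Product: 30 (2R,3R,4aS,5S,8aR)-5-[(5R)-5-hydroxyoctyl]-2-methyldecahydroquinolin-3-yl (2E)-oct-2-enoate, via N-Boc hydroxy ester 29 (not isolated)
Conditions: HF·pyridine, THF/pyridine, 0 °C → rt; then TFA, CH2Cl2, 0 °C; aq. NaHCO3
Reagents that add atoms: none
Why: Fluoride-mediated desilylation while nitrogen is still protected, then acidolysis of the Boc group (loss of the tert-butyl cation and decarboxylation), with the amine kept protonated until the cold basic work-up so that O-to-N acyl migration is avoided.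

Compound list
1 | (R)-2-propyloxirane, (R)-1,2-epoxypentane | CCC[C@@H]1CO1 | starting material
2 | 1-bromo-4-chlorobutane | ClCCCCBr | starting material
3 | (4-chlorobutyl)magnesium bromide | ClCCCC[Mg]Br | intermediate
4 | (4R)-9-chlorononan-4-ol | CCC[C@@H](O)CCCCCCl | intermediate
5 | tert-butyl{[(4R)-9-chlorononan-4-yl]oxy}diphenylsilane | CCC[C@@H](O[Si](c1ccccc1)(c1ccccc1)C(C)(C)C)CCCCCCl | intermediate
6 | tert-butyl{[(4R)-9-iodononan-4-yl]oxy}diphenylsilane | CCC[C@@H](O[Si](c1ccccc1)(c1ccccc1)C(C)(C)C)CCCCCI | intermediate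
7 | {(6R)-6-[(tert-butyldiphenylsilyl)oxy]nonyl}triphenylphosphonium iodide | CCC[C@@H](O[Si](c1ccccc1)(c1ccccc1)C(C)(C)C)CCCCC[P+](c1ccccc1)(c1ccccc1)c1ccccc1.[I-] | intermediate
8 | tert-butyl (4R)-4-formyl-2,2-dimethyl-1,3-oxazolidine-3-carboxylate | O=C[C@H]1COC(C)(C)N1C(=O)OC(C)(C)C | starting material
9 | (+)-B-allyldiisopinocampheylborane, (−)-α-pinene series | C=CCB([C@H]1C[C@H]2C[C@@H]([C@@H]1C)C2(C)C)[C@H]1C[C@H]2C[C@@H]([C@@H]1C)C2(C)C | starting material
10 | tert-butyl (4R)-4-[(1R)-1-{[bis(isopinocampheyl)boranyl]oxy}but-3-en-1-yl]-2,2-dimethyl-1,3-oxazolidine-3-carboxylate | C=CC[C@@H](OB([C@H]2C[C@H]3C[C@@H]([C@@H]2C)C3(C)C)[C@H]2C[C@H]3C[C@@H]([C@@H]2C)C3(C)C)[C@H]1COC(C)(C)N1C(=O)OC(C)(C)C | intermediate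
11 | tert-butyl (4R)-4-[(1R)-1-hydroxybut-3-en-1-yl]-2,2-dimethyl-1,3-oxazolidine-3-carboxylate | C=CC[C@@H](O)[C@H]1COC(C)(C)N1C(=O)OC(C)(C)C | intermediate
12 | tert-butyl (4R)-4-[(1R)-1-(benzyloxy)but-3-en-1-yl]-2,2-dimethyl-1,3-oxazolidine-3-carboxylate | C=CC[C@@H](OCc1ccccc1)[C@H]1COC(C)(C)N1C(=O)OC(C)(C)C | intermediate
13 | tert-butyl (4R)-4-[(1R)-1-(benzyloxy)-2-(1,2,4-trioxolan-3-yl)ethyl]-2,2-dimethyl-1,3-oxazolidine-3-carboxylate (ozonide, both epimers at the trioxolane carbon) | O1OC(OC1)C[C@@H](OCc1ccccc1)[C@H]1COC(C)(C)N1C(=O)OC(C)(C)C | intermediate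
14 | tert-butyl (4R)-4-[(1R)-1-(benzyloxy)-3-oxopropyl]-2,2-dimethyl-1,3-oxazolidine-3-carboxylate | O=CC[C@@H](OCc1ccccc1)[C@H]1COC(C)(C)N1C(=O)OC(C)(C)C | intermediate
15 | {(6R)-6-[(tert-butyldiphenylsilyl)oxy]nonylidene}triphenylphosphorane | CCC[C@@H](O[Si](c1ccccc1)(c1ccccc1)C(C)(C)C)CCCCC=P(c1ccccc1)(c1ccccc1)c1ccccc1 | intermediate
16 | tert-butyl (4R)-4-[(1R,3Z,9R)-1-(benzyloxy)-9-[(tert-butyldiphenylsilyl)oxy]dodec-3-en-1-yl]-2,2-dimethyl-1,3-oxazolidine-3-carboxylate | CCC[C@@H](O[Si](c1ccccc1)(c1ccccc1)C(C)(C)C)CCCC/C=C\C[C@@H](OCc1ccccc1)[C@H]1COC(C)(C)N1C(=O)OC(C)(C)C | intermediate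
17 | tert-butyl N-[(2R,3R,5Z,11R)-3-(benzyloxy)-11-[(tert-butyldiphenylsilyl)oxy]-1-hydroxytetradec-5-en-2-yl]carbamate | OC[C@@H](NC(=O)OC(C)(C)C)[C@H](OCc1ccccc1)C/C=C\CCCC[C@H](O[Si](c1ccccc1)(c1ccccc1)C(C)(C)C)CCC | intermediate
18 | (4R)-4-[(1R,3Z,9R)-1-(benzyloxy)-9-[(tert-butyldiphenylsilyl)oxy]dodec-3-en-1-yl]-1,3-oxazolidin-2-one | O=C1OC[C@@H](N1)[C@H](OCc1ccccc1)C/C=C\CCCC[C@H](O[Si](c1ccccc1)(c1ccccc1)C(C)(C)C)CCC | intermediate
19 | (E)-but-2-enal | C/C=C/C=O | starting material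
20 | (4R)-4-[(1R,3Z,9R)-1-(benzyloxy)-9-[(tert-butyldiphenylsilyl)oxy]dodec-3-en-1-yl]-3-[(1E)-buta-1,3-dien-1-yl]-1,3-oxazolidin-2-one | C=C/C=C/N1C(=O)OC[C@@H]1[C@H](OCc1ccccc1)C/C=C\CCCC[C@H](O[Si](c1ccccc1)(c1ccccc1)C(C)(C)C)CCC | intermediate
21 | (3aR,4R,5aS,6S,9aR)-4-(benzyloxy)-6-{(5R)-5-[(tert-butyldiphenylsilyl)oxy]octyl}-3,3a,4,5,5a,6,7,9a-octahydro-1H-[1,3]oxazolo[3,4-a]quinolin-1-one | c1ccccc1CO[C@@H]1C[C@H]2[C@@H](CCCC[C@H](O[Si](c3ccccc3)(c3ccccc3)C(C)(C)C)CCC)CC=C[C@H]2N2[C@@H]1COC2=O | intermediate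
22 | sodium (2S,3R,4aS,5S,8aR)-3-(benzyloxy)-5-{(5R)-5-[(tert-butyldiphenylsilyl)oxy]octyl}-2-[(phenylsulfanyl)methyl]-3,4,4a,5,6,8a-hexahydroquinoline-1(2H)-carboxylate | c1ccccc1CO[C@@H]1C[C@H]2[C@@H](CCCC[C@H](O[Si](c3ccccc3)(c3ccccc3)C(C)(C)C)CCC)CC=C[C@H]2N(C([O-])=O)[C@@H]1CSc1ccccc1.[Na+] | intermediate
23 | (2S,3R,4aS,5S,8aR)-3-(benzyloxy)-5-{(5R)-5-[(tert-butyldiphenylsilyl)oxy]octyl}-2-[(phenylsulfanyl)methyl]-1,2,3,4,4a,5,6,8a-octahydroquinoline | c1ccccc1CO[C@@H]1C[C@H]2[C@@H](CCCC[C@H](O[Si](c3ccccc3)(c3ccccc3)C(C)(C)C)CCC)CC=C[C@H]2N[C@@H]1CSc1ccccc1 | intermediate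
24 | (2R,3R,4aS,5S,8aR)-3-(benzyloxy)-5-{(5R)-5-[(tert-butyldiphenylsilyl)oxy]octyl}-2-methyldecahydroquinoline | c1ccccc1CO[C@@H]1C[C@H]2[C@@H](CCCC[C@H](O[Si](c3ccccc3)(c3ccccc3)C(C)(C)C)CCC)CCC[C@H]2N[C@@H]1C | intermediate
25 | tert-butyl (2R,3R,4aS,5S,8aR)-3-(benzyloxy)-5-{(5R)-5-[(tert-butyldiphenylsilyl)oxy]octyl}-2-methyloctahydroquinoline-1(2H)-carboxylate | c1ccccc1CO[C@@H]1C[C@H]2[C@@H](CCCC[C@H](O[Si](c3ccccc3)(c3ccccc3)C(C)(C)C)CCC)CCC[C@H]2N(C(=O)OC(C)(C)C)[C@@H]1C | intermediate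
26 | tert-butyl (2R,3R,4aS,5S,8aR)-5-{(5R)-5-[(tert-butyldiphenylsilyl)oxy]octyl}-3-hydroxy-2-methyloctahydroquinoline-1(2H)-carboxylate | O[C@@H]1C[C@H]2[C@@H](CCCC[C@H](O[Si](c3ccccc3)(c3ccccc3)C(C)(C)C)CCC)CCC[C@H]2N(C(=O)OC(C)(C)C)[C@@H]1C | intermediate
27 | (2E)-oct-2-enoic acid | CCCCC/C=C/C(=O)O | starting material
28 | tert-butyl (2R,3R,4aS,5S,8aR)-5-{(5R)-5-[(tert-butyldiphenylsilyl)oxy]octyl}-2-methyl-3-{[(2E)-oct-2-enoyl]oxy}octahydroquinoline-1(2H)-carboxylate | CCCCC/C=C/C(=O)O[C@@H]1C[C@H]2[C@@H](CCCC[C@H](O[Si](c3ccccc3)(c3ccccc3)C(C)(C)C)CCC)CCC[C@H]2N(C(=O)OC(C)(C)C)[C@@H]1C | intermediate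
29 | tert-butyl (2R,3R,4aS,5S,8aR)-5-[(5R)-5-hydroxyoctyl]-2-methyl-3-{[(2E)-oct-2-enoyl]oxy}octahydroquinoline-1(2H)-carboxylate | CCCCC/C=C/C(=O)O[C@@H]1C[C@H]2[C@@H](CCCC[C@H](O)CCC)CCC[C@H]2N(C(=O)OC(C)(C)C)[C@@H]1C | intermediate
30 | (2R,3R,4aS,5S,8aR)-5-[(5R)-5-hydroxyoctyl]-2-methyldecahydroquinolin-3-yl (2E)-oct-2-enoate | CCCCC/C=C/C(=O)O[C@@H]1C[C@H]2[C@@H](CCCC[C@H](O)CCC)CCC[C@H]2N[C@@H]1C | target

Total step count: 16. Longest linear sequence: 13 steps (steps 4–16 from aldehyde 8; the side-chain branch, steps 1–3 then 7–16, is equally long).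

Steps most likely to fail

Step 11. The exo, trans-fusing mode or a boat-type approach to the other π-face may compete, and the dienamide may decay thermally before the unactivated alkene adds. Fallback: move the activation into the diene so that closure runs at lower temperature. It sets out from 18 and returns at 24. Conjugate addition of the carbamate N–H of 18 to but-3-yn-2-one (DABCO cat., MeCN) should give the vinylogous imide F1. Enol silylation (KN(SiMe3)2, TBSCl, THF, −78 °C) should give the 1-amido-3-silyloxydiene F2, a diene class that cycloadds well below 190 °C. Heating in toluene at 110–140 °C should close it through the same chair to the C7 silyl enol ether cycloadduct F3. Cold dilute HCl in THF should give the C7 ketone F4, and ethane-1,2-dithiol with BF3·OEt2 the dithiolane F5. PhSNa as in step 12 should give the amino sulfide F6, and Raney Ni as in step 13 removes both sulfur functions to give 24.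

Step 10. Condensation at the hindered carbamate N–H may be slow, so that aza-Michael addition and self-condensation of the enal take over, and acid may erode the silyl ether. Fallback: build the diene by alkylation and isomerisation under basic or neutral conditions. It sets out from 18 and returns at 20. N-Alkylation with 1-bromobut-2-yne (NaH, DMF, 0 °C) should give the N-(but-2-ynyl)oxazolidinone F7. Base-catalysed propargyl-to-allenyl isomerisation (KOtBu cat., THF) should give the allenamide F8. A thermal or camphorsulfonic-acid-catalysed 1,3-hydrogen shift should then give the (E)-dienamide 20, if wished in the same pot as step 11.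

Step 12. SN2 attack at the β-branched O–CH2 carbon may be slow, so that reversible attack at the carbamate carbonyl or cleavage of the silyl ether wins. Fallback: hydrolyse the carbamate and deoxygenate the primary alcohol. It sets out from 21 and returns at 25. Ba(OH)2·8H2O in EtOH/H2O at 80 °C (acyl–oxygen cleavage) should give the amino alcohol F9. Boc2O should give the N-Boc alcohol F10, and I2, PPh3 and imidazole the primary iodide F11. Hydrogenation over Pd/C with Et3N should cleave the C–I bond and saturate C7=C8 while the amine base spares the benzyl ether, giving 25, the intermediate of step 14.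

Further compounds
F1 | step 11 | (4R)-4-[(1R,3Z,9R)-1-(benzyloxy)-9-[(tert-butyldiphenylsilyl)oxy]dodec-3-en-1-yl]-3-[(1E)-3-oxobut-1-en-1-yl]-1,3-oxazolidin-2-one | CC(=O)/C=C/N1C(=O)OC[C@@H]1[C@H](OCc1ccccc1)C/C=C\CCCC[C@H](O[Si](c1ccccc1)(c1ccccc1)C(C)(C)C)CCC
F2 | step 11 | (4R)-4-[(1R,3Z,9R)-1-(benzyloxy)-9-[(tert-butyldiphenylsilyl)oxy]dodec-3-en-1-yl]-3-[(1E)-3-[(tert-butyldimethylsilyl)oxy]buta-1,3-dien-1-yl]-1,3-oxazolidin-2-one | C=C(O[Si](C)(C)C(C)(C)C)/C=C/N1C(=O)OC[C@@H]1[C@H](OCc1ccccc1)C/C=C\CCCC[C@H](O[Si](c1ccccc1)(c1ccccc1)C(C)(C)C)CCC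
F3 | step 11 | C7 tert-butyldimethylsilyl enol ether analogue of 21 (silyloxy group on C7 of the C7=C8 bond) | c1ccccc1CO[C@@H]1C[C@H]2[C@@H](CCCC[C@H](O[Si](c3ccccc3)(c3ccccc3)C(C)(C)C)CCC)CC(O[Si](C)(C)C(C)(C)C)=C[C@H]2N2[C@@H]1COC2=O
F4 | step 11 | C7 ketone analogue of 21 (C7=O, C8 saturated) | c1ccccc1CO[C@@H]1C[C@H]2[C@@H](CCCC[C@H](O[Si](c3ccccc3)(c3ccccc3)C(C)(C)C)CCC)CC(=O)C[C@H]2N2[C@@H]1COC2=O
F5 | step 11 | C7 spiro-1,3-dithiolane of F4 | c1ccccc1CO[C@@H]1C[C@H]2[C@@H](CCCC[C@H](O[Si](c3ccccc3)(c3ccccc3)C(C)(C)C)CCC)CC3(SCCS3)C[C@H]2N2[C@@H]1COC2=O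
F6 | step 11 | (2S,3R,4aS,5S,8aR)-3-(benzyloxy)-5-{(5R)-5-[(tert-butyldiphenylsilyl)oxy]octyl}-2-[(phenylsulfanyl)methyl]decahydroquinoline C7 spiro-1,3-dithiolane | c1ccccc1CO[C@@H]1C[C@H]2[C@@H](CCCC[C@H](O[Si](c3ccccc3)(c3ccccc3)C(C)(C)C)CCC)CC3(SCCS3)C[C@H]2N[C@@H]1CSc1ccccc1
F7 | step 10 | (4R)-4-[(1R,3Z,9R)-1-(benzyloxy)-9-[(tert-butyldiphenylsilyl)oxy]dodec-3-en-1-yl]-3-(but-2-yn-1-yl)-1,3-oxazolidin-2-one | CC#CCN1C(=O)OC[C@@H]1[C@H](OCc1ccccc1)C/C=C\CCCC[C@H](O[Si](c1ccccc1)(c1ccccc1)C(C)(C)C)CCC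
F8 | step 10 | (4R)-4-[(1R,3Z,9R)-1-(benzyloxy)-9-[(tert-butyldiphenylsilyl)oxy]dodec-3-en-1-yl]-3-(buta-1,2-dien-1-yl)-1,3-oxazolidin-2-one (both allene epimers) | CC=C=CN1C(=O)OC[C@@H]1[C@H](OCc1ccccc1)C/C=C\CCCC[C@H](O[Si](c1ccccc1)(c1ccccc1)C(C)(C)C)CCC
F9 | step 12 | [(2R,3R,4aS,5S,8aR)-3-(benzyloxy)-5-{(5R)-5-[(tert-butyldiphenylsilyl)oxy]octyl}-1,2,3,4,4a,5,6,8a-octahydroquinolin-2-yl]methanol | c1ccccc1CO[C@@H]1C[C@H]2[C@@H](CCCC[C@H](O[Si](c3ccccc3)(c3ccccc3)C(C)(C)C)CCC)CC=C[C@H]2N[C@@H]1CO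
F10 | step 12 | tert-butyl (2R,3R,4aS,5S,8aR)-3-(benzyloxy)-5-{(5R)-5-[(tert-butyldiphenylsilyl)oxy]octyl}-2-(hydroxymethyl)-3,4,4a,5,6,8a-hexahydroquinoline-1(2H)-carboxylate | c1ccccc1CO[C@@H]1C[C@H]2[C@@H](CCCC[C@H](O[Si](c3ccccc3)(c3ccccc3)C(C)(C)C)CCC)CC=C[C@H]2N(C(=O)OC(C)(C)C)[C@@H]1CO
F11 | step 12 | tert-butyl (2S,3R,4aS,5S,8aR)-3-(benzyloxy)-5-{(5R)-5-[(tert-butyldiphenylsilyl)oxy]octyl}-2-(iodomethyl)-3,4,4a,5,6,8a-hexahydroquinoline-1(2H)-carboxylate | c1ccccc1CO[C@@H]1C[C@H]2[C@@H](CCCC[C@H](O[Si](c3ccccc3)(c3ccccc3)C(C)(C)C)CCC)CC=C[C@H]2N(C(=O)OC(C)(C)C)[C@@H]1CI
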